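**Retrosynthetic overview**

1. The triene is cut at C2'–C3' (Stille coupling) into the epoxyquinol vinylstannane 10 (rings A and B) and the bromodienamide 19 (ring C).
2. Ring C of 19 is made by a cationic ring expansion: the cyclobutene 17 adds to the N-acylformimidate 16, and a 1,2-acyl shift onto the N-acyliminium carbon turns the four-membered ring into the 2-amido-cyclopentane-1,3-dione.
3. 10 comes from anti-addition of a stannylvinyllithium to the epoxy ketone 8 (sets the carbinol), which comes from asymmetric epoxidation of the quinone monoketal 7 (sets both oxirane carbons), itself from oxidative dearomatisation of the anilide 5.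
4. 5 is the amide of 3-aminophenol with the dienoic acid 3, which is made by cross-metathesis of vinylcyclohexane with pentadienoic acid.
5. Ring order: ring A (cyclohexane) is bought; ring B is the benzene ring of 3-aminophenol, dearomatised in step 3 and epoxidised in step 4; ring C is formed in step 10; the rings are joined in step 11.

Assumption: the target is the (4R,5S,6R) epoxyquinol as drawn, with the aminocyclopentanedione in its enol form; 11, 14 and 17 are bought as such, and the two Me3Si groups of 17 are protecting groups on a C4O2 core.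

**Step 1**
Reactants: 1 vinylcyclohexane; 2 (2E)-penta-2,4-dienoic acid
Product: 3 (2E,4E)-5-cyclohexylpenta-2,4-dienoic acid
Conditions: 1 (3 equiv), second-generation Hoveyda–Grubbs catalyst RuCl2(H2IMes)(=CH-C6H4-2-OiPr) (3 mol %), CH2Cl2, 40 °C; recrystallise
Reagents that add atoms: none
Why: Olefin cross-metathesis takes place only at the terminal C4=C5 bond of 2 (the acrylic C2=C3 bond is electron-poor and internal) and gives the conjugated E-alkene under thermodynamic control with loss of ethylene.

**Step 2**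
Reactants: 3 (2E,4E)-5-cyclohexylpenta-2,4-dienoic acid; 4 3-aminophenol
Product: 5 (2E,4E)-5-cyclohexyl-N-(3-hydroxyphenyl)penta-2,4-dienamide
Conditions: EDC·HCl (1.1 equiv), HOBt (1.1 equiv), DMF, 0 °C to rt
Reagents that add atoms: none
Why: Carbodiimide/HOBt amide coupling, in which the aniline nitrogen is far more nucleophilic than the phenol oxygen toward the active ester, so only the anilide forms.

**Step 3**
Reactants: 5 (2E,4E)-5-cyclohexyl-N-(3-hydroxyphenyl)penta-2,4-dienamide
Product: 7 (2E,4E)-5-cyclohexyl-N-(6,6-dimethoxy-3-oxocyclohexa-1,4-dien-1-yl)penta-2,4-dienamide, via methoxyphenol 6 (not isolated)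
Conditions: PhI(OAc)2 (2.2 equiv), MeOH, 0 °C to rt
Reagents that add atoms: methanol, CO
Why: Hypervalent-iodine oxidative dearomatisation run twice in one flask: the phenoxenium-type intermediate from 5 is trapped by MeOH para to oxygen to give 6, and the second oxidation is steered by the new methoxy group to the same carbon, so the dimethyl ketal ends next to the amide-bearing carbon and the free ketone para to it.

**Step 4**
Reactants: 7 (2E,4E)-5-cyclohexyl-N-(6,6-dimethoxy-3-oxocyclohexa-1,4-dien-1-yl)penta-2,4-dienamide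
Product: 8 (2E,4E)-5-cyclohexyl-N-[(1S,6R)-5,5-dimethoxy-2-oxo-7-oxabicyclo[4.1.0]hept-3-en-4-yl]penta-2,4-dienamide
Conditions: t-BuOOH, aq NaOH, N-benzylcinchoninium or N-benzylcinchonidinium chloride (10 mol %, pseudoenantiomer chosen for the (1S,6R) configuration of 8), toluene, rt; recrystallise
Reagents that add atoms: tert-butyl hydroperoxide, CC(C)(C)OO
Why: Weitz–Scheffer nucleophilic epoxidation under chiral phase-transfer control: only the unsubstituted enone C=C reacts (the other is a deactivated vinylogous imide), and the cinchona ammonium–peroxide ion pair selects one enantiotopic face to set both oxirane carbons as (1S,6R) (the sense is confirmed by chiral HPLC), with ee raised by recrystallisation.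

**Step 5**
Reactants: 8 (2E,4E)-5-cyclohexyl-N-[(1S,6R)-5,5-dimethoxy-2-oxo-7-oxabicyclo[4.1.0]hept-3-en-4-yl]penta-2,4-dienamide
Product: 9 (2E,4E)-5-cyclohexyl-N-[(1S,2S,6R)-2-hydroxy-5,5-dimethoxy-2-[(E)-2-(tributylstannyl)ethenyl]-7-oxabicyclo[4.1.0]hept-3-en-4-yl]penta-2,4-dienamide
Conditions: LiN(SiMe3)2 (1.05 equiv), THF, −78 °C; then (E)-Bu3SnCH=CHLi (1.5 equiv, from (E)-Bu3SnCH=CHSnBu3 + n-BuLi, THF, −78 °C); aq NH4Cl
Reagents that add atoms: (E)-1,2-bis(tributylstannyl)ethene, CCCC[Sn](CCCC)(CCCC)/C=C/[Sn](CCCC)(CCCC)CCCC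
Why: 1,2-Addition of the alkenyllithium (from tin–lithium exchange) to the ketone of the N-lithiated substrate takes place on the face opposite the oxirane oxygen, which sets the tertiary carbinol with OH cis to the epoxide (2S here, 4R in the target) and brings in the E-vinylstannane.

**Step 6**
Reactants: 9 (2E,4E)-5-cyclohexyl-N-[(1S,2S,6R)-2-hydroxy-5,5-dimethoxy-2-[(E)-2-(tributylstannyl)ethenyl]-7-oxabicyclo[4.1.0]hept-3-en-4-yl]penta-2,4-dienamide
Product: 10 (2E,4E)-5-cyclohexyl-N-[(1R,5S,6S)-5-hydroxy-2-oxo-5-[(E)-2-(tributylstannyl)ethenyl]-7-oxabicyclo[4.1.0]hept-3-en-3-yl]penta-2,4-dienamide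
Conditions: montmorillonite K10 clay (acid-treated Al2Si4O10(OH)2·nH2O), wet CH2Cl2, rt
Reagents that add atoms: water, O
Why: Mild heterogeneous acid-catalysed ketal hydrolysis (through the oxocarbenium ion stabilised by the enamide) frees the ketone without protodestannylation or epoxide opening and leaves the stereocentres untouched.

**Step 7**
Reactants: 11 glutaconaldehyde potassium salt
Product: 12 (2E,4E)-5-bromopenta-2,4-dienal
Conditions: Ph3PBr2 (1.1 equiv), CH2Cl2, 0 °C to rt
Reagents that add atoms: triphenylphosphine dibromide, BrP(Br)(c1ccccc1)(c1ccccc1)c1ccccc1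
Why: Deoxybromination of a vinylogous carboxylate: O-phosphonium activation of the enolate oxygen and bromide addition–elimination give the thermodynamically preferred (2E,4E)-bromodienal and Ph3P=O.

**Step 8**
Reactants: 12 (2E,4E)-5-bromopenta-2,4-dienal
Product: 13 (2E,4E)-5-bromopenta-2,4-dienoic acid
Conditions: NaClO2, NaH2PO4, 2-methylbut-2-ene, t-BuOH/H2O, rt
Reagents that add atoms: sodium chlorite, [Na+].[O-]Cl=O
Why: Pinnick chlorite oxidation converts the enal into the acid without touching the bromodiene, the alkene scavenger removing HOCl.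

**Step 9**
Reactants: 13 (2E,4E)-5-bromopenta-2,4-dienoic acid; 14 ethyl formimidate hydrochloride
Product: 16 ethyl N-[(2E,4E)-5-bromopenta-2,4-dienoyl]formimidate, via acid chloride 15 (not isolated)
Conditions: (COCl)2, cat. DMF, CH2Cl2, 0 °C to rt, evaporate; then 14, Et3N (2.2 equiv), CH2Cl2, −30 to 0 °C; filter, concentrate, use crude
Reagents that add atoms: none
Why: Acid chloride formation followed by N-acylation of the formimidate set free at low temperature by Et3N is the standard way to N-acyl imidates, and the product carries the N–C unit of ring C at the formate oxidation level.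

**Step 10**
Reactants: 16 ethyl N-[(2E,4E)-5-bromopenta-2,4-dienoyl]formimidate; 17 1,2-bis(trimethylsilyloxy)cyclobut-1-ene
Product: 19 (2E,4E)-5-bromo-N-(2-hydroxy-5-oxocyclopent-1-en-1-yl)penta-2,4-dienamide, via Mannich adduct 18 (not isolated)
Conditions: 17 (1.2 equiv), BF3·OEt2 (3 equiv), CH2Cl2, −78 °C to rt; H2O work-up
Reagents that add atoms: none
Why: Proposed new method: BF3 activates the N-acylformimidate as an N-acylimine-type electrophile for Mukaiyama–Mannich attack by the enediol bis-silyl ether to give α-ethoxy amide 18, BF3 then ionises the ethoxy group to an N-acyliminium ion, and the ring acyl carbon of the strained 2-siloxycyclobutanone migrates to the iminium carbon in a stepwise cationic 1,2-shift (the carbinol carbon becomes a silyloxocarbenium ion and then a ketone), so the four-membered ring expands to the 2-amido-1,3-dione that enolises to 19; the closest known chemistry is the acetal-based geminal acylation (Mukaiyama aldol then pinacol-type ring expansion of 2-siloxycyclobutanones to cyclopentane-1,3-diones), together with the α-iminol rearrangement and N-acyliminium amidoalkylation, none of which has been run with an N-acylformimidate to give a 2-acylamino-1,3-dione.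

**Step 11**
Reactants: 10 (2E,4E)-5-cyclohexyl-N-[(1R,5S,6S)-5-hydroxy-2-oxo-5-[(E)-2-(tributylstannyl)ethenyl]-7-oxabicyclo[4.1.0]hept-3-en-3-yl]penta-2,4-dienamide; 19 (2E,4E)-5-bromo-N-(2-hydroxy-5-oxocyclopent-1-en-1-yl)penta-2,4-dienamide
Product: 20 (2E,4E)-5-cyclohexyl-N-[(1R,5R,6S)-5-hydroxy-5-[(1E,3E,5E)-7-[(2-hydroxy-5-oxocyclopent-1-en-1-yl)amino]-7-oxohepta-1,3,5-trien-1-yl]-2-oxo-7-oxabicyclo[4.1.0]hept-3-en-3-yl]penta-2,4-dienamide
Conditions: PdCl2(MeCN)2 (5 mol %), DMF, rt, dark
Reagents that add atoms: none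
Why: Stille cross-coupling of the alkenylstannane with the alkenyl bromide under ligand-free palladium catalysis proceeds with retention at both alkenes and gives the all-E triene at room temperature in the presence of the free tertiary alcohol, the epoxide and the acidic enol.

**Compound list**

1 | vinylcyclohexane | C=CC1CCCCC1 | starting material
2 | (2E)-penta-2,4-dienoic acid | OC(=O)/C=C/C=C | starting material
3 | (2E,4E)-5-cyclohexylpenta-2,4-dienoic acid | OC(=O)/C=C/C=C/C1CCCCC1 | intermediate
4 | 3-aminophenol | Nc1cccc(O)c1 | starting material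
5 | (2E,4E)-5-cyclohexyl-N-(3-hydroxyphenyl)penta-2,4-dienamide | O=C(/C=C/C=C/C1CCCCC1)Nc1cccc(O)c1 | intermediate
6 | (2E,4E)-5-cyclohexyl-N-(5-hydroxy-2-methoxyphenyl)penta-2,4-dienamide | O=C(/C=C/C=C/C1CCCCC1)Nc1cc(O)ccc1OC | intermediate
7 | (2E,4E)-5-cyclohexyl-N-(6,6-dimethoxy-3-oxocyclohexa-1,4-dien-1-yl)penta-2,4-dienamide | O=C(/C=C/C=C/C1CCCCC1)NC1=CC(=O)C=CC1(OC)OC | intermediate
8 | (2E,4E)-5-cyclohexyl-N-[(1S,6R)-5,5-dimethoxy-2-oxo-7-oxabicyclo[4.1.0]hept-3-en-4-yl]penta-2,4-dienamide | O=C(/C=C/C=C/C1CCCCC1)NC1=CC(=O)[C@H]2O[C@H]2C1(OC)OC | intermediate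
9 | (2E,4E)-5-cyclohexyl-N-[(1S,2S,6R)-2-hydroxy-5,5-dimethoxy-2-[(E)-2-(tributylstannyl)ethenyl]-7-oxabicyclo[4.1.0]hept-3-en-4-yl]penta-2,4-dienamide (hydroxyl cis to the oxirane oxygen) | O=C(/C=C/C=C/C1CCCCC1)NC1=C[C@](O)(/C=C/[Sn](CCCC)(CCCC)CCCC)[C@H]2O[C@H]2C1(OC)OC | intermediate
10 | (2E,4E)-5-cyclohexyl-N-[(1R,5S,6S)-5-hydroxy-2-oxo-5-[(E)-2-(tributylstannyl)ethenyl]-7-oxabicyclo[4.1.0]hept-3-en-3-yl]penta-2,4-dienamide (hydroxyl cis to the oxirane oxygen) | O=C(/C=C/C=C/C1CCCCC1)NC1=C[C@](O)(/C=C/[Sn](CCCC)(CCCC)CCCC)[C@H]2O[C@H]2C1=O | intermediate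
11 | glutaconaldehyde potassium salt (potassium (1E,3E)-5-oxopenta-1,3-dien-1-olate) | [K+].[O-]/C=C/C=C/C=O | starting material
12 | (2E,4E)-5-bromopenta-2,4-dienal | O=C/C=C/C=C/Br | intermediate
13 | (2E,4E)-5-bromopenta-2,4-dienoic acid | OC(=O)/C=C/C=C/Br | intermediate
14 | ethyl formimidate hydrochloride | Cl.CCOC=N | starting material
15 | (2E,4E)-5-bromopenta-2,4-dienoyl chloride | ClC(=O)/C=C/C=C/Br | intermediate
16 | ethyl N-[(2E,4E)-5-bromopenta-2,4-dienoyl]formimidate | CCOC=NC(=O)/C=C/C=C/Br | intermediate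
17 | 1,2-bis(trimethylsilyloxy)cyclobut-1-ene | C[Si](C)(C)OC1=C(O[Si](C)(C)C)CC1 | starting material
18 | (2E,4E)-5-bromo-N-{ethoxy[2-oxo-1-(trimethylsilyloxy)cyclobutyl]methyl}penta-2,4-dienamide (diastereomer mixture; drawn as the N–H form) | CCOC(NC(=O)/C=C/C=C/Br)C1(O[Si](C)(C)C)CCC1=O | intermediate
19 | (2E,4E)-5-bromo-N-(2-hydroxy-5-oxocyclopent-1-en-1-yl)penta-2,4-dienamide | O=C(/C=C/C=C/Br)NC1=C(O)CCC1=O | intermediate
20 | (2E,4E)-5-cyclohexyl-N-[(1R,5R,6S)-5-hydroxy-5-[(1E,3E,5E)-7-[(2-hydroxy-5-oxocyclopent-1-en-1-yl)amino]-7-oxohepta-1,3,5-trien-1-yl]-2-oxo-7-oxabicyclo[4.1.0]hept-3-en-3-yl]penta-2,4-dienamide (4R,5S,6R in cyclohexenone numbering; hydroxyl cis to the oxirane oxygen) | O=C(/C=C/C=C/C1CCCCC1)NC1=C[C@](O)(/C=C/C=C/C=C/C(=O)NC2=C(O)CCC2=O)[C@H]2O[C@H]2C1=O | target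

**Step count**

Total: 11 steps. Longest linear sequence: 7 steps (1–6, then 11). The second branch is 4 steps (7–10) before the coupling.

**Three steps most likely to fail**

Step 10 (the new ring expansion). The risks are attack at the wrong site, alkyl instead of acyl migration, and loss of the amide instead of the ethoxy group on ionisation. The fallback sets out from 13 and comes back at 19, and it also bypasses step 9. Cyclopentane-1,3-dione F1 (bought) is nitrosated with NaNO2 in aqueous HCl at 0 °C to 2-(hydroxyimino)cyclopentane-1,3-dione F2. F2 is hydrogenated over palladium on carbon (Pd/C) in ethanolic HCl to 2-amino-3-hydroxycyclopent-2-en-1-one hydrochloride F3. Acid 13 is turned into acid chloride 15 as in step 9 and used to N-acylate F3 (Et3N, CH2Cl2/DMF, 0 °C), which gives 19. All three operations are known chemistry.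

Step 3 (double oxidation of a para-unsubstituted phenol). The risks are ortho attack of methanol and over-oxidation to the quinone. The fallback sets out from 5 and comes back at 7 and installs the para oxygen stepwise. Teuber oxidation of 5 with (KSO3)2NO in buffered aqueous acetone gives (2E,4E)-5-cyclohexyl-N-(3,6-dioxocyclohexa-1,4-dien-1-yl)penta-2,4-dienamide F4. Reduction with Na2S2O4 gives (2E,4E)-5-cyclohexyl-N-(2,5-dihydroxyphenyl)penta-2,4-dienamide F5. O-Methylation with Me2SO4 and K2CO3 in acetone gives (2E,4E)-5-cyclohexyl-N-(2,5-dimethoxyphenyl)penta-2,4-dienamide F6. Oxidation of F6 with PhI(OAc)2 in MeOH, the established route from 2,5-dimethoxyanilides, then gives 7.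

Step 4 (asymmetric epoxidation). The risks are a modest yield and an ee that depends on recrystallisation. The fallback sets out from 7 and comes back at 8 and replaces asymmetric catalysis by resolution. Epoxidation of 7 without chiral control (t-BuOOH, DBU, CH2Cl2) gives 8 together with its mirror image, (2E,4E)-5-cyclohexyl-N-[(1R,6S)-5,5-dimethoxy-2-oxo-7-oxabicyclo[4.1.0]hept-3-en-4-yl]penta-2,4-dienamide F7. The two are separated by preparative HPLC on an amylose tris(3,5-dimethylphenylcarbamate) phase; 8 is taken on and F7 is discarded.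

**Further compounds**

F1 | step 10 | cyclopentane-1,3-dione (bought) | O=C1CCC(=O)C1
F2 | step 10 | 2-(hydroxyimino)cyclopentane-1,3-dione | ON=C1C(=O)CCC1=O
F3 | step 10 | 2-amino-3-hydroxycyclopent-2-en-1-one hydrochloride | Cl.NC1=C(O)CCC1=O
F4 | step 3 | (2E,4E)-5-cyclohexyl-N-(3,6-dioxocyclohexa-1,4-dien-1-yl)penta-2,4-dienamide | O=C(/C=C/C=C/C1CCCCC1)NC1=CC(=O)C=CC1=O
F5 | step 3 | (2E,4E)-5-cyclohexyl-N-(2,5-dihydroxyphenyl)penta-2,4-dienamide | O=C(/C=C/C=C/C1CCCCC1)Nc1cc(O)ccc1O
F6 | step 3 | (2E,4E)-5-cyclohexyl-N-(2,5-dimethoxyphenyl)penta-2,4-dienamide | O=C(/C=C/C=C/C1CCCCC1)Nc1cc(OC)ccc1OC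
F7 | step 4 | (2E,4E)-5-cyclohexyl-N-[(1R,6S)-5,5-dimethoxy-2-oxo-7-oxabicyclo[4.1.0]hept-3-en-4-yl]penta-2,4-dienamide | O=C(/C=C/C=C/C1CCCCC1)NC1=CC(=O)[C@@H]2O[C@@H]2C1(OC)OC
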